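**Retrosynthetic overview**

1. The target comes from hydrogenolysis of its 3-O-benzyl ether, which comes from O8-methylation of a 5,8-hydroquinone, itself made by reduction of a 6,7-dimethoxy-5,8-quinone.
2. The feature used: O5 and O8 of ring A stand para, so ring A can be carried as a 5,8-quinone (C5=O, C8=O) whose C6 and C7 are electrophilic. After reduction, the C5 hydroxyl is tied to C4=O by a hydrogen bond, so only the C8 hydroxyl is methylated.
3. The C6–O and C7–O bonds come from a 6,7-dichloro-5,8-quinone and NaOMe. The dichloroquinone comes from the parent quinone by two hydrochlorination/re-oxidation cycles, and the parent quinone from a 5,8-dimethoxyflavone with (NH4)2Ce(NO3)6.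
4. Rings A and B are bought. Ring C (the pyranone) is the only ring formed, by Allan–Robinson condensation of an ω-benzyloxy-2-hydroxy-3,6-dimethoxyacetophenone with 4-methoxybenzoic anhydride. The ketone comes from ortho-lithiation of MOM-protected 2,5-dimethoxyphenol and a Weinreb amide.

Key step: step 9

Remark: the first chloride (step 7) and the first methoxide (step 9) are drawn at C6, the carbon conjugated to the more electrophilic C8 carbonyl. Attack at C7 instead would lead to the same compounds 17 and 19.

**Route**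

Step 1
Reactants: 1 2,5-dimethoxyphenol
Product: 2 1,4-dimethoxy-2-(methoxymethoxy)benzene
Conditions: MOMCl, K2CO3, acetone, 0 °C → rt
Reagents that add atoms: chloromethyl methyl ether, COCCl
Why: Williamson-type O-alkylation of the phenoxide by the reactive α-chloro ether gives the MOM ether, chosen as a strong directing group for the ortho-lithiation of step 3.

Step 2
Reactants: 3 benzyloxyacetyl chloride
Product: 4 2-(benzyloxy)-N-methoxy-N-methylacetamide
Conditions: MeNHOMe·HCl, K2CO3, EtOAc/H2O, 0 °C → rt
Reagents that add atoms: N,O-dimethylhydroxylamine hydrochloride, CNOC.Cl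
Why: Schotten–Baumann N-acylation gives the Weinreb amide, which accepts one aryllithium only and so avoids the over-addition expected with the acid chloride itself.

Step 3
Reactants: 2 1,4-dimethoxy-2-(methoxymethoxy)benzene; 4 2-(benzyloxy)-N-methoxy-N-methylacetamide
Product: 7 2-(benzyloxy)-1-[3,6-dimethoxy-2-(methoxymethoxy)phenyl]ethan-1-one, via aryllithium 5 (not isolated), via tetrahedral lithium alkoxide 6 (not isolated)
Conditions: n-BuLi, THF, 0 °C; then 4, −78 → 0 °C; sat. aq NH4Cl
Reagents that add atoms: none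
Why: Directed ortho-metalation occurs at the one position flanked by OMOM and OMe, and the Weinreb ketone synthesis stops at the chelated adduct 6, which releases the ketone only on aqueous quench.

Step 4
Reactants: 7 2-(benzyloxy)-1-[3,6-dimethoxy-2-(methoxymethoxy)phenyl]ethan-1-one
Product: 8 2-(benzyloxy)-1-(2-hydroxy-3,6-dimethoxyphenyl)ethan-1-one
Conditions: TsOH·H2O (cat.), MeOH, 50 °C
Reagents that add atoms: none
Why: Acid-catalysed acetal exchange transfers the methoxymethyl group to methanol and frees the phenol, while the benzyl and methyl ethers, which are not acetals, stay intact.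

Step 5
Reactants: 8 2-(benzyloxy)-1-(2-hydroxy-3,6-dimethoxyphenyl)ethan-1-one; 9 4-methoxybenzoic anhydride
Product: 12 3-(benzyloxy)-5,8-dimethoxy-2-(4-methoxyphenyl)-4H-chromen-4-one, via aryl 4-methoxybenzoate 10 (not isolated), via 1,3-diketone 11 (not isolated)
Conditions: sodium 4-methoxybenzoate, neat, 175 °C; then KOH, EtOH/H2O, reflux
Reagents that add atoms: none
Why: Allan–Robinson flavone synthesis, in which O-aroylation, base-mediated acyl transfer to the α-carbon (Baker–Venkataraman type) and cyclodehydration close ring C with the ω-benzyloxy group ending at C3.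

Step 6
Reactants: 12 3-(benzyloxy)-5,8-dimethoxy-2-(4-methoxyphenyl)-4H-chromen-4-one
Product: 13 3-(benzyloxy)-2-(4-methoxyphenyl)-4H-chromene-4,5,8-trione
Conditions: (NH4)2Ce(NO3)6, MeCN/H2O, 0 °C
Reagents that add atoms: water, O
Why: Oxidative demethylation of the para-dimethoxyarene by tetravalent cerium (single-electron oxidation, attack of water, loss of methanol) should give the para-quinone, since ring A is the most electron-rich arene present and a plain benzyl ether, unlike a 4-methoxybenzyl ether, resists this oxidant.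

Step 7
Reactants: 13 3-(benzyloxy)-2-(4-methoxyphenyl)-4H-chromene-4,5,8-trione
Product: 15 3-(benzyloxy)-6-chloro-2-(4-methoxyphenyl)-4H-chromene-4,5,8-trione, via 6-chloro-5,8-dihydroxyflavone 14 (not isolated)
Conditions: HCl (4 M in 1,4-dioxane), CH2Cl2, 0 °C → rt; evaporate; then Ag2O, MgSO4, CH2Cl2, rt
Reagents that add atoms: hydrogen chloride, Cl
Why: Hydrohalogenation of a quinone, in which chloride adds in a conjugate sense to the enedione, the adduct enolizes to the chlorohydroquinone, and Ag2O re-oxidizes it to the chloroquinone.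

Step 8
Reactants: 15 3-(benzyloxy)-6-chloro-2-(4-methoxyphenyl)-4H-chromene-4,5,8-trione
Product: 17 3-(benzyloxy)-6,7-dichloro-2-(4-methoxyphenyl)-4H-chromene-4,5,8-trione, via 6,7-dichloro-5,8-dihydroxyflavone 16 (not isolated)
Conditions: HCl (4 M in 1,4-dioxane), AcOH, rt; evaporate; then Ag2O, MgSO4, CH2Cl2, rt
Reagents that add atoms: hydrogen chloride, Cl
Why: The same conjugate addition of HCl, now possible only at the remaining C–H carbon of the quinone ring (C7), followed by Ag2O re-oxidation, should give the 6,7-dichloroquinone without any regiochemical question.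

Step 9
Reactants: 17 3-(benzyloxy)-6,7-dichloro-2-(4-methoxyphenyl)-4H-chromene-4,5,8-trione
Product: 19 3-(benzyloxy)-6,7-dimethoxy-2-(4-methoxyphenyl)-4H-chromene-4,5,8-trione, via 7-chloro-6-methoxyquinone 18 (not isolated)
Conditions: NaOMe (2.1 equiv), MeOH/THF, −40 → 0 °C; then AcOH
Reagents that add atoms: sodium methoxide, C[O-].[Na+]
Why: Methoxide adds to C6 of the chlorinated enedione (conjugate to the C8 carbonyl, the more electrophilic one because C5=O is a vinylogous ester of O1), the enolate expels chloride to give 18, and the same addition–elimination at C7 gives 19. The closest known reaction is the conversion of 2,3-dichloro-1,4-naphthoquinone into 2,3-dimethoxy-1,4-naphthoquinone by NaOMe in methanol. No ring is closed and no stereocentre is formed; the two new bonds are C6–O and C7–O. The selectivity needed is chemoselectivity for C6 and C7 over C8a and C2 of the pyranone, which also carry an oxygen leaving group, and over the carbonyl carbons. It should be secured because chloride on a doubly activated vinylogous acid chloride carbon is by far the better leaving group, because hemiketal formation at a carbonyl is reversible, and because the base is limited to 2.1 equivalents at low temperature and quenched with acetic acid before work-up. The order of the two substitutions is immaterial, since both converge on 19.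

Step 10
Reactants: 19 3-(benzyloxy)-6,7-dimethoxy-2-(4-methoxyphenyl)-4H-chromene-4,5,8-trione
Product: 20 3-(benzyloxy)-5,8-dihydroxy-6,7-dimethoxy-2-(4-methoxyphenyl)-4H-chromen-4-one
Conditions: Na2S2O4, EtOAc/H2O, rt, Ar
Reagents that add atoms: none
Why: Two-electron reduction of the quinone to the hydroquinone by dithionite aromatizes ring A and reveals the C5 and C8 hydroxyls without touching the chromone or the benzyl ether.

Step 11
Reactants: 20 3-(benzyloxy)-5,8-dihydroxy-6,7-dimethoxy-2-(4-methoxyphenyl)-4H-chromen-4-one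
Product: 21 3-(benzyloxy)-5-hydroxy-6,7,8-trimethoxy-2-(4-methoxyphenyl)-4H-chromen-4-one
Conditions: MeI (1.1 equiv), K2CO3 (1.1 equiv), degassed DMF, rt, Ar
Reagents that add atoms: iodomethane, CI
Why: Williamson O-methylation with one equivalent of MeI should go to the C8 hydroxyl, because the C5 hydroxyl is held in a six-membered hydrogen-bonded chelate with C4=O and is far less readily deprotonated and alkylated (the classical partial methylation of 5-hydroxyflavones).

Step 12
Reactants: 21 3-(benzyloxy)-5-hydroxy-6,7,8-trimethoxy-2-(4-methoxyphenyl)-4H-chromen-4-one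
Product: 22 3,5-dihydroxy-6,7,8,4'-tetramethoxyflavone
Conditions: H2 (1 atm), 10% Pd/C, EtOAc/MeOH, rt
Reagents that add atoms: none
Why: Catalytic hydrogenolysis of the benzyl ether frees the C3 hydroxyl, while the tetrasubstituted, conjugated C2=C3 bond of the flavone and the aryl methyl ethers should not be reduced under these mild conditions.

**Compound list**

1 | 2,5-dimethoxyphenol | COc1ccc(OC)c(O)c1 | starting material
2 | 1,4-dimethoxy-2-(methoxymethoxy)benzene | COCOc1cc(OC)ccc1OC | intermediate
3 | benzyloxyacetyl chloride | O=C(Cl)COCc1ccccc1 | starting material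
4 | 2-(benzyloxy)-N-methoxy-N-methylacetamide | CON(C)C(=O)COCc1ccccc1 | intermediate
5 | [3,6-dimethoxy-2-(methoxymethoxy)phenyl]lithium | [Li]c1c(OC)ccc(OC)c1OCOC | intermediate
6 | lithium 2-(benzyloxy)-1-[3,6-dimethoxy-2-(methoxymethoxy)phenyl]-1-[methoxy(methyl)amino]ethan-1-olate (racemic) | COCOc1c(OC)ccc(OC)c1C([O-])(COCc1ccccc1)N(C)OC.[Li+] | intermediate
7 | 2-(benzyloxy)-1-[3,6-dimethoxy-2-(methoxymethoxy)phenyl]ethan-1-one | COCOc1c(OC)ccc(OC)c1C(=O)COCc1ccccc1 | intermediate
8 | 2-(benzyloxy)-1-(2-hydroxy-3,6-dimethoxyphenyl)ethan-1-one | COc1ccc(OC)c(C(=O)COCc2ccccc2)c1O | intermediate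
9 | 4-methoxybenzoic anhydride | COc1ccc(C(=O)OC(=O)c2ccc(OC)cc2)cc1 | starting material
10 | 2-[2-(benzyloxy)acetyl]-3,6-dimethoxyphenyl 4-methoxybenzoate | COc1ccc(C(=O)Oc2c(OC)ccc(OC)c2C(=O)COCc2ccccc2)cc1 | intermediate
11 | 2-(benzyloxy)-1-(2-hydroxy-3,6-dimethoxyphenyl)-3-(4-methoxyphenyl)propane-1,3-dione (racemic, enolizable) | COc1ccc(C(=O)C(OCc2ccccc2)C(=O)c2c(OC)ccc(OC)c2O)cc1 | intermediate
12 | 3-(benzyloxy)-5,8-dimethoxy-2-(4-methoxyphenyl)-4H-chromen-4-one | COc1ccc(-c2oc3c(OC)ccc(OC)c3c(=O)c2OCc2ccccc2)cc1 | intermediate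
13 | 3-(benzyloxy)-2-(4-methoxyphenyl)-4H-chromene-4,5,8-trione | COc1ccc(-c2oc3c(c(=O)c2OCc2ccccc2)C(=O)C=CC3=O)cc1 | intermediate
14 | 3-(benzyloxy)-6-chloro-5,8-dihydroxy-2-(4-methoxyphenyl)-4H-chromen-4-one | COc1ccc(-c2oc3c(O)cc(Cl)c(O)c3c(=O)c2OCc2ccccc2)cc1 | intermediate
15 | 3-(benzyloxy)-6-chloro-2-(4-methoxyphenyl)-4H-chromene-4,5,8-trione | COc1ccc(-c2oc3c(c(=O)c2OCc2ccccc2)C(=O)C(Cl)=CC3=O)cc1 | intermediate
16 | 3-(benzyloxy)-6,7-dichloro-5,8-dihydroxy-2-(4-methoxyphenyl)-4H-chromen-4-one | COc1ccc(-c2oc3c(O)c(Cl)c(Cl)c(O)c3c(=O)c2OCc2ccccc2)cc1 | intermediate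
17 | 3-(benzyloxy)-6,7-dichloro-2-(4-methoxyphenyl)-4H-chromene-4,5,8-trione | COc1ccc(-c2oc3c(c(=O)c2OCc2ccccc2)C(=O)C(Cl)=C(Cl)C3=O)cc1 | intermediate
18 | 3-(benzyloxy)-7-chloro-6-methoxy-2-(4-methoxyphenyl)-4H-chromene-4,5,8-trione | COc1ccc(-c2oc3c(c(=O)c2OCc2ccccc2)C(=O)C(OC)=C(Cl)C3=O)cc1 | intermediate
19 | 3-(benzyloxy)-6,7-dimethoxy-2-(4-methoxyphenyl)-4H-chromene-4,5,8-trione | COc1ccc(-c2oc3c(c(=O)c2OCc2ccccc2)C(=O)C(OC)=C(OC)C3=O)cc1 | intermediate
20 | 3-(benzyloxy)-5,8-dihydroxy-6,7-dimethoxy-2-(4-methoxyphenyl)-4H-chromen-4-one | COc1ccc(-c2oc3c(O)c(OC)c(OC)c(O)c3c(=O)c2OCc2ccccc2)cc1 | intermediate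
21 | 3-(benzyloxy)-5-hydroxy-6,7,8-trimethoxy-2-(4-methoxyphenyl)-4H-chromen-4-one | COc1ccc(-c2oc3c(OC)c(OC)c(OC)c(O)c3c(=O)c2OCc2ccccc2)cc1 | intermediate
22 | 3,5-dihydroxy-6,7,8,4'-tetramethoxyflavone | COc1ccc(-c2oc3c(OC)c(OC)c(OC)c(O)c3c(=O)c2O)cc1 | target

**Step count**

Total step count: 12. Longest linear sequence: 11 steps (step 1, then steps 3 to 12; step 2 is a one-step side branch).

**Steps most likely to fail**

Step 9. Methoxide may attack C8a or C2 and open the pyranone, or the second substitution may stall at the vinylogous ester 18 so that forcing conditions destroy the tricarbonyl system. The fallback sets out from Weinreb amide 4 and anhydride 9 and comes back at target 22. It builds ring A with all its oxygens in place and uses no quinone.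
- Commercial 3,4,5-trimethoxyphenol would be protected (MOMCl, K2CO3, acetone) as 1,2,3-trimethoxy-5-(methoxymethoxy)benzene F1.
- Lithiation between OMOM and OMe (n-BuLi, THF, 0 °C) and acylation with 4 would give 2-(benzyloxy)-1-[2,3,4-trimethoxy-6-(methoxymethoxy)phenyl]ethan-1-one F2.
- TsOH in MeOH would release 2-(benzyloxy)-1-(6-hydroxy-2,3,4-trimethoxyphenyl)ethan-1-one F3.
- Allan–Robinson condensation with 9, as in step 5, would give 3-(benzyloxy)-5,6,7-trimethoxy-2-(4-methoxyphenyl)-4H-chromen-4-one F4.
- NBS in MeCN would brominate C8, the only free position of the electron-rich ring A, to give 3-(benzyloxy)-8-bromo-5,6,7-trimethoxy-2-(4-methoxyphenyl)-4H-chromen-4-one F5.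
- Ullmann-type methoxylation (NaOMe, CuBr, DMF/MeOH, 100 °C), to which a plain flavone is far less sensitive than the quinone, would give 3-(benzyloxy)-5,6,7,8-tetramethoxy-2-(4-methoxyphenyl)-4H-chromen-4-one F6.
- BCl3 (CH2Cl2, −78 → 0 °C) would then cleave the benzyl ether and, through chelation to C4=O, only the C5 methyl ether, to give 22.

Step 8. Conjugate addition of chloride to the already chlorinated quinone may be slow or reversible, and long exposure to acid may erode the material. The fallback sets out from 15 and comes back at 17. It replaces conjugate addition to the quinone by electrophilic substitution on the hydroquinone. Na2S2O4 would reduce 15 to the chlorohydroquinone 14. SO2Cl2 in AcOH would chlorinate the single free position of its electron-rich ring A, much faster than ring B, to give 16. Ag2O would oxidize 16 to 17. No new compound arises.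

Step 11. The hydroquinone may be re-oxidized to quinone 19 in the basic medium, and alkylation may spread to O5 once its hydrogen bond is broken by deprotonation. The fallback sets out from 20 and comes back at target 22. It moves the O5/O8 differentiation from the alkylation to a dealkylation. Exhaustive methylation (excess Me2SO4, K2CO3, acetone, reflux, Ar) would give 3-(benzyloxy)-5,6,7,8-tetramethoxy-2-(4-methoxyphenyl)-4H-chromen-4-one F7. BCl3 (CH2Cl2, −78 → 0 °C) would cleave the benzyl ether and the chelation-activated C5 methyl ether in one operation to give 22.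

**Further compounds**

F1 | step 9 | 1,2,3-trimethoxy-5-(methoxymethoxy)benzene | COCOc1cc(OC)c(OC)c(OC)c1
F2 | step 9 | 2-(benzyloxy)-1-[2,3,4-trimethoxy-6-(methoxymethoxy)phenyl]ethan-1-one | COCOc1cc(OC)c(OC)c(OC)c1C(=O)COCc1ccccc1
F3 | step 9 | 2-(benzyloxy)-1-(6-hydroxy-2,3,4-trimethoxyphenyl)ethan-1-one | COc1cc(O)c(C(=O)COCc2ccccc2)c(OC)c1OC
F4 | step 9 | 3-(benzyloxy)-5,6,7-trimethoxy-2-(4-methoxyphenyl)-4H-chromen-4-one | COc1ccc(-c2oc3cc(OC)c(OC)c(OC)c3c(=O)c2OCc2ccccc2)cc1
F5 | step 9 | 3-(benzyloxy)-8-bromo-5,6,7-trimethoxy-2-(4-methoxyphenyl)-4H-chromen-4-one | COc1ccc(-c2oc3c(Br)c(OC)c(OC)c(OC)c3c(=O)c2OCc2ccccc2)cc1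
F6 | step 9 | 3-(benzyloxy)-5,6,7,8-tetramethoxy-2-(4-methoxyphenyl)-4H-chromen-4-one | COc1ccc(-c2oc3c(OC)c(OC)c(OC)c(OC)c3c(=O)c2OCc2ccccc2)cc1
F0 | step 8 | none | none
F7 | step 11 | 3-(benzyloxy)-5,6,7,8-tetramethoxy-2-(4-methoxyphenyl)-4H-chromen-4-one | COc1ccc(-c2oc3c(OC)c(OC)c(OC)c(OC)c3c(=O)c2OCc2ccccc2)cc1
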